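**Plan**

- Retrosynthesis: the hydroxy-methoxy-quinone is taken back to a 2,3,5,6-tetramethoxyphenyl ring (C–O changes only) and the C3' methyl to a lactone carbonyl. The C2'=C3' alkene is then cut by ring-closing metathesis, followed by the aryl ester C–O bond, the C3'–C4' bond (malonate alkylation) and the cyclohexene C1–CH2 bond (Johnson–Claisen).
- Enabling feature: on the E C2'=C3' alkene the C3' methyl is cis to C1', and C1' sits on a ring carbon whose ortho neighbour carries oxygen. Tying that oxygen to the methyl carbon at the carboxyl oxidation level gives a 7-membered lactone (O, C=O, C3', C2', C1' and two arene carbons) that can hold only this geometry.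
- Forward: an allylphenol (3 steps) and a chiral 2-substituted acrylic acid (7 steps) are joined as an aryl ester. Metathesis closes the only new ring, hydride reopens it, the CH2OH group is reduced to the C3' methyl, and the quinone is unveiled last.
- Stereochemistry: the (S) ring stereocentre is set by a CBS reduction and carried from oxygen to carbon by the suprafacial Johnson–Claisen shift. The E alkene is set by the cis-only 7-membered ring.

Key step: step 12

Remark: chain carbons are numbered C1' (CH2 on the quinone ring) to C5' (CH2 on the cyclohexene); the (S)-oxazaborolidine is assumed to treat the 2-methylvinyl flank of 2,4,4-trimethylcyclohex-2-enone as the large carbonyl substituent, as for other 2-substituted cyclohex-2-enones.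

**Route**

Step 1
Reactants: 1 2,4,5-trimethoxybenzaldehyde
Product: 3 2,4,5-trimethoxyphenol, via aryl formate 2 (not isolated)
Conditions: mCPBA, CH2Cl2, 0 °C → rt; then K2CO3 (cat.), MeOH, rt, under N2
Reagents that add atoms: 3-chloroperoxybenzoic acid (mCPBA) OOC(=O)c1cccc(Cl)c1
Why: Baeyer–Villiger (Dakin-type) oxidation, in which the electron-rich aryl group migrates to oxygen to give formate 2, which base-catalysed methanolysis cleaves to the phenol.

Step 2
Reactants: 3 2,4,5-trimethoxyphenol
Product: 4 1-(allyloxy)-2,4,5-trimethoxybenzene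
Conditions: allyl bromide, K2CO3, acetone, reflux
Reagents that add atoms: allyl bromide C=CCBr
Why: Williamson ether synthesis, an SN2 reaction of the phenoxide with a primary allylic bromide.

Step 3
Reactants: 4 1-(allyloxy)-2,4,5-trimethoxybenzene
Product: 6 2-allyl-3,4,6-trimethoxyphenol, via dienone 5 (not isolated)
Conditions: PhNEt2, 190 °C
Reagents that add atoms: none
Why: aromatic Claisen rearrangement, whose [3,3]-shift can end productively only at the single unsubstituted ortho carbon (the other ortho and the para carbon carry methoxy groups), after which dienone 5 re-aromatises by tautomerisation.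

Step 4
Reactants: 7 2,4,4-trimethylcyclohex-2-en-1-one
Product: 8 (R)-2,4,4-trimethylcyclohex-2-en-1-ol
Conditions: (S)-Me-CBS oxazaborolidine [(S)-1-methyl-3,3-diphenyltetrahydro-1H,3H-pyrrolo[1,2-c][1,3,2]oxazaborole] (10 mol%), BH3·SMe2, THF, −20 °C
Reagents that add atoms: none
Why: Corey–Bakshi–Shibata reduction, in which the oxazaborolidine–borane complex binds the carbonyl oxygen anti to the 2-methylvinyl flank and should deliver hydride to the face that gives the (R)-carbinol, the same sense as acetophenone to (R)-1-phenylethanol.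

Step 5
Reactants: 8 (R)-2,4,4-trimethylcyclohex-2-en-1-ol; 9 triethyl orthoacetate
Product: 11 ethyl 2-[(S)-2,6,6-trimethylcyclohex-2-en-1-yl]acetate, via ketene acetal 10 (not isolated)
Conditions: MeC(OEt)3 (excess), EtCO2H (cat.), 145 °C, EtOH distilled off
Reagents that add atoms: triethyl orthoacetate (compound 9) CCOC(C)(OCC)OCC
Why: Johnson–Claisen rearrangement, in which orthoester exchange and loss of ethanol give ketene acetal 10, whose suprafacial [3,3]-shift forms the new C–C bond at the alkene terminus on the ring face that carried oxygen, so the (R)-carbinol becomes the (S)-configured allylic carbon while the alkene moves to the 2,3-position.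

Step 6
Reactants: 11 ethyl 2-[(S)-2,6,6-trimethylcyclohex-2-en-1-yl]acetate
Product: 12 2-[(S)-2,6,6-trimethylcyclohex-2-en-1-yl]ethan-1-ol
Conditions: LiAlH4, Et2O, 0 °C
Reagents that add atoms: none
Why: hydride reduction of an ester to the primary alcohol, to which the stereocentre and the trisubstituted alkene are inert.

Step 7
Reactants: 12 2-[(S)-2,6,6-trimethylcyclohex-2-en-1-yl]ethan-1-ol
Product: 13 (S)-6-(2-iodoethyl)-1,5,5-trimethylcyclohex-1-ene
Conditions: I2, PPh3, imidazole, CH2Cl2, 0 °C → rt
Reagents that add atoms: iodine II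
Why: Appel-type iodination, in which iodide displaces the alkoxyphosphonium group by SN2 at an unhindered primary carbon.

Step 8
Reactants: 13 (S)-6-(2-iodoethyl)-1,5,5-trimethylcyclohex-1-ene; 14 diethyl malonate
Product: 15 diethyl 2-{2-[(S)-2,6,6-trimethylcyclohex-2-en-1-yl]ethyl}malonate
Conditions: NaH, diethyl malonate (3 equiv), THF/DMF, 0 °C; then 13, 60 °C
Reagents that add atoms: diethyl malonate (compound 14) CCOC(=O)CC(=O)OCC
Why: malonic ester alkylation, an SN2 reaction of sodiomalonate with a primary iodide in which excess malonate suppresses dialkylation.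

Step 9
Reactants: 15 diethyl 2-{2-[(S)-2,6,6-trimethylcyclohex-2-en-1-yl]ethyl}malonate
Product: 16 2-{2-[(S)-2,6,6-trimethylcyclohex-2-en-1-yl]ethyl}malonic acid
Conditions: KOH, EtOH/H2O, reflux; then cold dilute HCl
Reagents that add atoms: potassium hydroxide [K+].[OH-]
Why: saponification of both esters by acyl–oxygen cleavage, with cold acidification to avoid premature decarboxylation and acid-induced migration of the ring alkene.

Step 10
Reactants: 16 2-{2-[(S)-2,6,6-trimethylcyclohex-2-en-1-yl]ethyl}malonic acid
Product: 18 2-methylene-4-[(S)-2,6,6-trimethylcyclohex-2-en-1-yl]butanoic acid, via Mannich base 17 (not isolated)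
Conditions: (CH2O)n, Et2NH, EtOAc, reflux
Reagents that add atoms: formaldehyde (as paraformaldehyde) C=O
Why: Mannich reaction of the malonic acid with formaldehyde and diethylamine gives Mannich base 17, which loses CO2 and diethylamine in a decarboxylative elimination to leave the 2-substituted acrylic acid.

Step 11
Reactants: 18 2-methylene-4-[(S)-2,6,6-trimethylcyclohex-2-en-1-yl]butanoic acid; 6 2-allyl-3,4,6-trimethoxyphenol
Product: 19 2-allyl-3,4,6-trimethoxyphenyl 2-methylene-4-[(S)-2,6,6-trimethylcyclohex-2-en-1-yl]butanoate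
Conditions: DCC, 4-(dimethylamino)pyridine (cat.), CH2Cl2, 0 °C → rt
Reagents that add atoms: none
Why: Steglich esterification, in which the O-acylisourea is relayed through an acylpyridinium ion to the hindered phenol.

Step 12
Reactants: 19 2-allyl-3,4,6-trimethoxyphenyl 2-methylene-4-[(S)-2,6,6-trimethylcyclohex-2-en-1-yl]butanoate
Product: 20 6,7,9-trimethoxy-3-{2-[(S)-2,6,6-trimethylcyclohex-2-en-1-yl]ethyl}-1-benzoxepin-2(5H)-one
Conditions: second-generation Grubbs catalyst (H2IMes)(PCy3)Cl2Ru=CHPh (5–10 mol%), 1,4-benzoquinone (10 mol%), toluene (0.005 M), 80 °C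
Reagents that add atoms: none
Why: The catalyst initiates at the monosubstituted allyl alkene, the resulting ruthenium alkylidene adds to the 1,1-disubstituted acrylate alkene in an intramolecular [2+2] cycloaddition, and cycloreversion of the ruthenacyclobutane releases the cyclic trisubstituted alkene with loss of ethylene. The closest known reaction is ring-closing olefin metathesis of an acrylate ester onto a tethered terminal alkene, an established way to α-substituted α,β-unsaturated lactones. The 7-membered ring (O1, C2, C3, C4, C5, C5a, C9a) closes by forming the C3=C4 double bond, which is C3'=C2' of the target chain, between the α-carbon of the acrylate and the internal carbon of the allyl group. No stereocentre is formed and the remote (S) centre is untouched; the alkene geometry is dictated by the ring, because a 7-membered ring can hold only a cis endocyclic alkene, which places C1' and the carbonyl carbon cis and becomes the E geometry once that carbon is the C3' methyl. The step needs chemoselectivity for the two terminal alkenes over the ring alkene, secured by the low reactivity of that hindered trisubstituted alkene. It also needs ring closure to outrun dimerisation and allyl-to-propenyl migration, secured by the ortho placement of the two arms, high dilution and 1,4-benzoquinone as a scavenger of ruthenium hydrides.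

Step 13
Reactants: 20 6,7,9-trimethoxy-3-{2-[(S)-2,6,6-trimethylcyclohex-2-en-1-yl]ethyl}-1-benzoxepin-2(5H)-one
Product: 21 2-[(Z)-3-(hydroxymethyl)-5-[(S)-2,6,6-trimethylcyclohex-2-en-1-yl]pent-2-en-1-yl]-3,4,6-trimethoxyphenol
Conditions: i-Bu2AlH (4 equiv), CH2Cl2, −78 → 0 °C; aq. potassium sodium tartrate work-up
Reagents that add atoms: none
Why: double 1,2-hydride reduction of the activated aryl ester releases the phenol and the primary allylic alcohol without touching the alkene, so the cis relation of C1' and the former carbonyl carbon is kept in the open chain.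

Step 14
Reactants: 21 2-[(Z)-3-(hydroxymethyl)-5-[(S)-2,6,6-trimethylcyclohex-2-en-1-yl]pent-2-en-1-yl]-3,4,6-trimethoxyphenol
Product: 22 (Z)-4-(2,3,5,6-tetramethoxyphenyl)-2-{2-[(S)-2,6,6-trimethylcyclohex-2-en-1-yl]ethyl}but-2-en-1-ol
Conditions: MeI, K2CO3, DMF, rt
Reagents that add atoms: iodomethane CI
Why: Williamson methylation in which carbonate deprotonates only the phenol and not the aliphatic alcohol, which removes the acidic and nucleophilic phenol before the next step and makes the arene symmetric about the chain axis.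

Step 15
Reactants: 22 (Z)-4-(2,3,5,6-tetramethoxyphenyl)-2-{2-[(S)-2,6,6-trimethylcyclohex-2-en-1-yl]ethyl}but-2-en-1-ol
Product: 24 1,2,4,5-tetramethoxy-3-[(E)-3-methyl-5-[(S)-2,6,6-trimethylcyclohex-2-en-1-yl]pent-2-en-1-yl]benzene, via pyridinium sulfate 23 (not isolated)
Conditions: SO3·pyridine, THF, 0 °C → rt; then LiAlH4, THF, 0 °C → rt
Reagents that add atoms: none
Why: deoxygenation of an allylic alcohol through its sulfate monoester, in which hydride from LiAlH4 displaces sulfate at the primary carbon by SN2 and so leaves the position and geometry of the alkene unchanged.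

Step 16
Reactants: 24 1,2,4,5-tetramethoxy-3-[(E)-3-methyl-5-[(S)-2,6,6-trimethylcyclohex-2-en-1-yl]pent-2-en-1-yl]benzene
Product: 25 2,5-dimethoxy-3-[(E)-3-methyl-5-[(S)-2,6,6-trimethylcyclohex-2-en-1-yl]pent-2-en-1-yl]cyclohexa-2,5-diene-1,4-dione
Conditions: (NH4)2Ce(NO3)6 (2.5 equiv), MeCN/H2O, 0 °C
Reagents that add atoms: water O
Why: oxidative demethylation of a para-dimethoxyarene by tetravalent cerium, in which two one-electron oxidations and attack of water at the two ipso carbons give the quinone, and the symmetry of the arene makes either para pair lead to the same 2,5-dimethoxyquinone.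

Step 17
Reactants: 25 2,5-dimethoxy-3-[(E)-3-methyl-5-[(S)-2,6,6-trimethylcyclohex-2-en-1-yl]pent-2-en-1-yl]cyclohexa-2,5-diene-1,4-dione
Product: 26 2-hydroxy-5-methoxy-3-[(E)-3-methyl-5-[(S)-2,6,6-trimethylcyclohex-2-en-1-yl]pent-2-en-1-yl]cyclohexa-2,5-diene-1,4-dione (target)
Conditions: HClO4 (aq), THF, 0 °C → rt
Reagents that add atoms: water O
Why: acid-catalysed hydrolysis of a vinylogous ester by addition–elimination, in which the methoxy group next to the chain is twisted out of the quinone plane by C1' and is less stabilised by conjugation than the one next to the ring CH, so water should replace it preferentially.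

**Compound list**

1 | 2,4,5-trimethoxybenzaldehyde | COc1cc(OC)c(C=O)cc1OC | starting material
2 | 2,4,5-trimethoxyphenyl formate | COc1cc(OC)c(OC=O)cc1OC | intermediate
3 | 2,4,5-trimethoxyphenol | COc1cc(OC)c(O)cc1OC | intermediate
4 | 1-(allyloxy)-2,4,5-trimethoxybenzene | C=CCOc1cc(OC)c(OC)cc1OC | intermediate
5 | 6-allyl-2,4,5-trimethoxycyclohexa-2,4-dien-1-one (racemic at C6) | C=CCC1C(=O)C(OC)=CC(OC)=C1OC | intermediate
6 | 2-allyl-3,4,6-trimethoxyphenol | C=CCc1c(O)c(OC)cc(OC)c1OC | intermediate
7 | 2,4,4-trimethylcyclohex-2-en-1-one | CC1=CC(C)(C)CCC1=O | starting material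
8 | (R)-2,4,4-trimethylcyclohex-2-en-1-ol | O[C@H]1C(C)=CC(C)(C)CC1 | intermediate
9 | triethyl orthoacetate | CCOC(C)(OCC)OCC | starting material
10 | 1-ethoxyvinyl (R)-2,4,4-trimethylcyclohex-2-en-1-yl ether (ketene acetal) | C=C(OCC)O[C@H]1C(C)=CC(C)(C)CC1 | intermediate
11 | ethyl 2-[(S)-2,6,6-trimethylcyclohex-2-en-1-yl]acetate | CCOC(=O)C[C@@H]1C(C)=CCCC1(C)C | intermediate
12 | 2-[(S)-2,6,6-trimethylcyclohex-2-en-1-yl]ethan-1-ol | OCC[C@@H]1C(C)=CCCC1(C)C | intermediate
13 | (S)-6-(2-iodoethyl)-1,5,5-trimethylcyclohex-1-ene | ICC[C@@H]1C(C)=CCCC1(C)C | intermediate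
14 | diethyl malonate | CCOC(=O)CC(=O)OCC | starting material
15 | diethyl 2-{2-[(S)-2,6,6-trimethylcyclohex-2-en-1-yl]ethyl}malonate | CCOC(=O)C(CC[C@@H]1C(C)=CCCC1(C)C)C(=O)OCC | intermediate
16 | 2-{2-[(S)-2,6,6-trimethylcyclohex-2-en-1-yl]ethyl}malonic acid | OC(=O)C(CC[C@@H]1C(C)=CCCC1(C)C)C(O)=O | intermediate
17 | 2-[(diethylamino)methyl]-2-{2-[(S)-2,6,6-trimethylcyclohex-2-en-1-yl]ethyl}malonic acid (Mannich base) | CCN(CC)CC(CC[C@@H]1C(C)=CCCC1(C)C)(C(O)=O)C(O)=O | intermediate
18 | 2-methylene-4-[(S)-2,6,6-trimethylcyclohex-2-en-1-yl]butanoic acid | C=C(CC[C@@H]1C(C)=CCCC1(C)C)C(O)=O | intermediate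
19 | 2-allyl-3,4,6-trimethoxyphenyl 2-methylene-4-[(S)-2,6,6-trimethylcyclohex-2-en-1-yl]butanoate | C=CCc1c(OC(=O)C(=C)CC[C@@H]2C(C)=CCCC2(C)C)c(OC)cc(OC)c1OC | intermediate
20 | 6,7,9-trimethoxy-3-{2-[(S)-2,6,6-trimethylcyclohex-2-en-1-yl]ethyl}-1-benzoxepin-2(5H)-one | O=C1Oc2c(OC)cc(OC)c(OC)c2CC=C1CC[C@@H]1C(C)=CCCC1(C)C | intermediate
21 | 2-[(Z)-3-(hydroxymethyl)-5-[(S)-2,6,6-trimethylcyclohex-2-en-1-yl]pent-2-en-1-yl]-3,4,6-trimethoxyphenol | OC/C(CC[C@@H]1C(C)=CCCC1(C)C)=C\Cc1c(O)c(OC)cc(OC)c1OC | intermediate
22 | (Z)-4-(2,3,5,6-tetramethoxyphenyl)-2-{2-[(S)-2,6,6-trimethylcyclohex-2-en-1-yl]ethyl}but-2-en-1-ol | OC/C(CC[C@@H]1C(C)=CCCC1(C)C)=C\Cc1c(OC)c(OC)cc(OC)c1OC | intermediate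
23 | pyridinium (Z)-4-(2,3,5,6-tetramethoxyphenyl)-2-{2-[(S)-2,6,6-trimethylcyclohex-2-en-1-yl]ethyl}but-2-en-1-yl sulfate | [O-]S(=O)(=O)OC/C(CC[C@@H]1C(C)=CCCC1(C)C)=C\Cc1c(OC)c(OC)cc(OC)c1OC.c1cc[nH+]cc1 | intermediate
24 | 1,2,4,5-tetramethoxy-3-[(E)-3-methyl-5-[(S)-2,6,6-trimethylcyclohex-2-en-1-yl]pent-2-en-1-yl]benzene | COc1cc(OC)c(OC)c(C/C=C(\C)CC[C@@H]2C(C)=CCCC2(C)C)c1OC | intermediate
25 | 2,5-dimethoxy-3-[(E)-3-methyl-5-[(S)-2,6,6-trimethylcyclohex-2-en-1-yl]pent-2-en-1-yl]cyclohexa-2,5-diene-1,4-dione | COC1=CC(=O)C(OC)=C(C/C=C(\C)CC[C@@H]2C(C)=CCCC2(C)C)C1=O | intermediate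
26 | 2-hydroxy-5-methoxy-3-[(E)-3-methyl-5-[(S)-2,6,6-trimethylcyclohex-2-en-1-yl]pent-2-en-1-yl]cyclohexa-2,5-diene-1,4-dione | COC1=CC(=O)C(O)=C(C/C=C(\C)CC[C@@H]2C(C)=CCCC2(C)C)C1=O | target

**Step count**

Total: 17 steps. Longest linear sequence: 14 steps (steps 4 to 17, from enone 7 to target 26).

**Steps most likely to fail**

Step 12 (ring-closing metathesis). The ruthenium alkylidene formed at the allyl terminus may engage the hindered, electron-poor acrylate alkene too slowly, so that migration of the allyl double bond into conjugation with the arene, or coupling of two allyl termini, outruns ring closure. The fallback gives up the tether and sets the geometry by a Z-selective Still–Gennari olefination, setting out from allylphenol 6 and iodide 13 and rejoining the route at allylic alcohol 22. O-Methylation of 6 (MeI, K2CO3, DMF) would give 3-allyl-1,2,4,5-tetramethoxybenzene F1, and Lemieux–Johnson cleavage of its only alkene (OsO4 cat., NaIO4, 2,6-lutidine, dioxane/H2O) would give (2,3,5,6-tetramethoxyphenyl)acetaldehyde F2. Separately, alkylation of the sodium salt of methyl bis(2,2,2-trifluoroethyl)phosphonoacetate with 13 (NaH, DMF) would give methyl 2-[bis(2,2,2-trifluoroethoxy)phosphoryl]-4-[(S)-2,6,6-trimethylcyclohex-2-en-1-yl]butanoate F3. Its potassium anion (KN(SiMe3)2, 18-crown-6, THF, −78 °C) should condense with F2 to give methyl (Z)-4-(2,3,5,6-tetramethoxyphenyl)-2-{2-[(S)-2,6,6-trimethylcyclohex-2-en-1-yl]ethyl}but-2-enoate F4, with the ester carbon cis to C1'. Reduction with i-Bu2AlH (CH2Cl2, −78 °C) would then give 22.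

Step 17 (selective hydrolysis). Water may add to the other vinylogous ester carbon or to both, and the strong acid may drive addition of the freed hydroxyl to the C2'=C3' alkene or migration of the ring alkene, which would erase the stereocentre. The fallback separates hydrolysis from regiocontrol, setting out from dimethoxyquinone 25 and ending at target 26. Exhaustive hydrolysis with aqueous NaOH in EtOH would give 2,5-dihydroxy-3-[(E)-3-methyl-5-[(S)-2,6,6-trimethylcyclohex-2-en-1-yl]pent-2-en-1-yl]cyclohexa-2,5-diene-1,4-dione F5. Acid-catalysed etherification of this vinylogous diacid (MeOH, H2SO4 cat., rt) under thermodynamic control should then place the single methyl group on the unhindered hydroxyl next to the ring CH, which gives 26.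

Step 15 (deoxygenation). Hydride may attack C2' in an SN2' sense and move the alkene to the exocyclic position, or sulfation may stay incomplete so that the alcohol is returned. The fallback uses an isolated allylic halide and a borohydride, setting out from alcohol 22 and rejoining at 24. Treatment with MsCl, LiCl and 2,4,6-collidine in DMF at 0 °C would give 3-[(Z)-3-(chloromethyl)-5-[(S)-2,6,6-trimethylcyclohex-2-en-1-yl]pent-2-en-1-yl]-1,2,4,5-tetramethoxybenzene F6, and LiEt3BH in THF at 0 °C should reduce this primary allylic chloride by direct SN2 displacement to 24.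

**Further compounds**

F1 | step 12 | 3-allyl-1,2,4,5-tetramethoxybenzene | C=CCc1c(OC)c(OC)cc(OC)c1OC
F2 | step 12 | (2,3,5,6-tetramethoxyphenyl)acetaldehyde | O=CCc1c(OC)c(OC)cc(OC)c1OC
F3 | step 12 | methyl 2-[bis(2,2,2-trifluoroethoxy)phosphoryl]-4-[(S)-2,6,6-trimethylcyclohex-2-en-1-yl]butanoate | COC(=O)C(CC[C@@H]1C(C)=CCCC1(C)C)P(=O)(OCC(F)(F)F)OCC(F)(F)F
F4 | step 12 | methyl (Z)-4-(2,3,5,6-tetramethoxyphenyl)-2-{2-[(S)-2,6,6-trimethylcyclohex-2-en-1-yl]ethyl}but-2-enoate | COC(=O)/C(CC[C@@H]1C(C)=CCCC1(C)C)=C\Cc1c(OC)c(OC)cc(OC)c1OC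
F5 | step 17 | 2,5-dihydroxy-3-[(E)-3-methyl-5-[(S)-2,6,6-trimethylcyclohex-2-en-1-yl]pent-2-en-1-yl]cyclohexa-2,5-diene-1,4-dione | OC1=CC(=O)C(O)=C(C/C=C(\C)CC[C@@H]2C(C)=CCCC2(C)C)C1=O
F6 | step 15 | 3-[(Z)-3-(chloromethyl)-5-[(S)-2,6,6-trimethylcyclohex-2-en-1-yl]pent-2-en-1-yl]-1,2,4,5-tetramethoxybenzene | ClC/C(CC[C@@H]1C(C)=CCCC1(C)C)=C\Cc1c(OC)c(OC)cc(OC)c1OC
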